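(The readings are calculated for an exercise.)

A small charge of initiator, 2 mol% of the free monomer, goes into two flasks held for 8.0 h, midnight at 80 °C and noon at 95 °C, and two earlier runs are at hand.

| flask | free monomer | protic impurity | initiator | temperature | remark | time |
|---|---|---|---|---|---|---|
| Saturday's | 0.25 M | 0.0125 M | 1.3 mol% | 75 °C | run made earlier |  |
| Sunday's | 0.25 M | 0.0125 M | 3 mol% | 88 °C | run made earlier |  |
| midnight | 0.25 M | 0.0125 M | 2 mol% | 80 °C |  | 8.0 h |
| noon | 0.25 M | 0.0125 M | 2 mol% | 95 °C |  | 8.0 h |

- Saturday's (time / h: monomer in chains / %, free monomer / %): 0.833: 86.4, 6.7; 1.33: 89.0, 1.0; 2.00: 90.4, 0.9; 4.00: 88.2, 0; 6.00: 92.5, 0; 10.0: 89.0, 0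
- Sunday's (time / h: monomer in chains / %, free monomer / %): 0.833: 92.6, 0; 1.33: 91.9, 0; 2.00: 94.4, 0.3; 4.00: 92.9, 0; 6.00: 92.9, 0; 10.0: 93.4, 0

(standard deviation of a reading: 1 percentage point)

- which flask leads in amount of monomer in chains, in percent of the free monomer charged ("all alike" within 1.5 percentage points) (midnight / noon / all alike)
- how much monomer in chains is there at the end, in percent of the free monomer charged: midnight
- how much monomer in chains is there at the end, in percent of the free monomer charged: noon

By 2.00 h, free monomer reads 0.9% on Saturday and 0.3% on Sunday, and the chain readings show no drift beyond their scatter. I therefore replace each plateau by its mean, which leaves lost shares of 9.97% on Saturday and 6.98% on Sunday.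

I assume that chains end by meeting in pairs. At fixed temperature the carriers then go as the root of the loading, and the share lost to a leak competing with growth goes as its inverse. So the lost share times the root of the loading should be one dimensionless number, measuring the leak against growth. Saturday gives 0.0114 and Sunday 0.0121, and I keep their mean as the leak number, 0.0117.

Both new flasks have the same loading, so each should lose 8.30% and hold 91.7% in chains. Was one number enough? The runs also differ in temperature, yet their two values, carried to this loading, part by 0.51 percentage points, inside the margin of 1.5 points. Noon, however, lies beyond Sunday's temperature.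

The forecast gives all alike, with 91.2% for midnight and 92.2% for noon: “A stoichiometric impurity effect seems somewhat more likely”.

The simulation gives all alike, with 91.6% at midnight and 92.5% at noon.

    free monomer + growing radical → monomer in chains + growing radical, rate k1*[growing radical]*[free monomer] (k = 5100 M⁻¹ s⁻¹, Ea = 44.0 kJ mol⁻¹)
    protic impurity + free monomer → quenched substrate (k = 0.00500 M⁻¹ s⁻¹, Ea = 86.0 kJ mol⁻¹)
    free monomer + monomer in chains → side product (k = 4.40 × 10⁻⁴ M⁻¹ s⁻¹, Ea = 76.0 kJ mol⁻¹)
    free monomer + initiating radical → growing radical + monomer in chains (k = 5400 M⁻¹ s⁻¹, Ea = 14.0 kJ mol⁻¹)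
    2 growing radical → dead chain (k = 5.90 × 10⁶ M⁻¹ s⁻¹, Ea = 14.0 kJ mol⁻¹)
    initiator → 2 initiating radical (k = 1.30 × 10⁻⁴ s⁻¹, Ea = 104 kJ mol⁻¹)
    (constants at 80 °C)

These results return leak numbers of 0.0119 for midnight and 0.0106 for noon, against my 0.0117. The neighbour is midnight with 0.5 mol% of initiator, where the leak number foretells a loss of 16.5%, so 83.5% in chains. That flask holds 84.9% in chains. Its side product stands at 11.3%, twice midnight's 5.84%, the factor the root asks for, while its quenched substrate goes from 2.55% to 3.80%.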